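The numbers in the tables stem from a simulated flask for substances that don't exist; noise was put on by code.

**Late plateau.** Late in both earlier runs target stands near 25.5 % of the charge, although Friday's charge is 4.00 times Sunday's. The flask should therefore end there too, and the question is how far its early peak rises above that level.

| setting | Sunday's | Friday's | flask |
|---|---|---|---|
| substrate | 0.60 M | 2.4 M | 1.2 M |
| gas phase | 42 mM (held) | 42 mM (held) | 42 mM (held) |
| remark | run made earlier | run made earlier |  |
| time |  |  | 15 min |

| Sunday's: time / min | Sunday's: target / % | Friday's: time / min | Friday's: target / % |
|---|---|---|---|
| 0.167 | 33 | 0.167 | 20 |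
| 0.333 | 54 | 0.333 | 27 |
| 0.833 | 36 | 0.833 | 43 |
| 2.00 | 26 | 2.00 | 30 |
| 5.00 | 26 | 5.00 | 25 |
| 12.0 | 27 | 12.0 | 24 |

(standard deviation of a reading: 2 percentage points)

- the moment within 15 min at which there is most target
- the amount of target, in percent of the substrate charged, at that time

- at the start none of the gas phase is in solution
- a reading or a percentage of target counts all its forms, free or not

**Two times.** The reckoning here follows the excess share: the highest reading less the plateau, as a fraction of the charge less the plateau. The fill time is the time of the first reading divided by the fraction then made: 0.506 min on Sunday, 0.835 min on Friday. Excess share times fill time gives 0.194 min on Sunday and 0.196 min on Friday. Their mean is the holding time 0.195 min, and holding time over fill time is the excess share.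

**This flask.** The flask's 1.2 M lies midway between the runs on a log scale, so its fill time is reckoned as the geometric mean of the two, 0.650 min, longer than the holding time. The share is 0.300, which puts the peak at 47.8 % by this reckoning. The forecast says 49 % at 0.6 min, a little more than this reckoning: “This is an interpolation, and the mechanism is not firmly established.”

**The result.** The flask peaks at 50.1 % at 0.573 min, and target ends at 26.0 %.

    gas phase ⇌ dissolved gas, rate k1*(csat - [dissolved gas]) (kL = 1.42 s⁻¹)
    substrate + dissolved gas → target (k = 2.56 M⁻¹ s⁻¹)
    crystals ⇌ target, rate k3*(cs3 - [target]) while solid is left; crystals form when [target] > cs3 (solubility = 1.10 M, k = 1.03 s⁻¹)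
    target ⇌ isomer of the product (K = 2.85, k = 0.0332 s⁻¹)

**Making against passing.** In the flask, half of the turnover of substrate and dissolved gas into target is done by 0.281 min, while the forward passing of target into isomer of the product alone gives dissolved target a half-life of 0.35 min. At 0.282 min dissolved target in the flask is made 2.22 times faster than used up, each step taken net. The flask's excess share comes to 0.326, against the 0.300 reckoned from the holding time. For a neighbouring flask with 3.0 M of substrate, the fill time extended along the same power of the charge is 0.905 min, the holding time then gives a peak of 41.9 %, and that neighbouring flask reaches 43.3 %.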